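The target is a cyclohexene (C1 = CHOAc, C2 = side-chain carbon, C3 = CH, C4 = CMe2, C5 = CHBr, C6 = CH2). Its C2=C3 double bond lies opposite the C5–C6 edge, which is the retron of a [4+2] cycloaddition. Cutting C1–C6 and C4–C5 gives a 1-acetoxy-4,4-dimethyl diene and a vinyl bromide equivalent. The key step is a catalytic enantioselective Diels–Alder reaction with 2-bromoacrolein. It closes the ring, brings in the acetate and the neopentyl bromine, and fixes C1. Its precursor is an acyclic 2-iodo dienyl acetate made in two steps. The formyl activator is then removed by radical decarboxylation. The iodide is turned into the bromochloroethyl chain through a chloromethyl ketone.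

Key step: step 4

Assumption: the sense of induction in step 4 is taken from this catalyst family with 2-bromoacrolein and simple dienes, where the (S)-catalyst is assumed to direct attack to the Re face of C2 of the enal. The route needs Si-face attack and so names the (R)-catalyst; the (S)-catalyst would be used if the sense is reversed for diene 3.

Step 1
Reactants: 1 (E)-4-methylpent-2-enal
Product: 2 (Z)-2-iodo-4-methylpent-2-enal
Conditions: I2, K2CO3, DMAP (cat.), THF–H2O, rt
Reagents that add atoms: iodine, II
Why: Nucleophile-catalysed α-iodination of an enal (Baylis–Hillman-type addition of DMAP, iodination of the enolate, loss of DMAP), which should give the Z isomer because CHO stays trans to the isopropyl group.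

Step 2
Reactants: 2 (Z)-2-iodo-4-methylpent-2-enal
Product: 3 (1Z)-2-iodo-4-methylpenta-1,3-dien-1-yl acetate
Conditions: isopropenyl acetate (solvent), p-TsOH (cat.), reflux, acetone distilled off
Reagents that add atoms: isopropenyl acetate, CC(=C)OC(C)=O
Why: Acid-catalysed enol acetylation by transesterification, in which loss of the γ-hydrogen gives the conjugated dienol and the s-trans enal places OAc trans to the isobutenyl group (1Z), while any 1E isomer cannot reach an s-cis form and should stay behind in step 4.

Step 3
Reactants: 4 acrolein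
Product: 6 2-bromoacrolein, via 2,3-dibromopropanal 5 (not isolated)
Conditions: Br2, CH2Cl2, −78 to 0 °C; then Et3N, 0 °C
Reagents that add atoms: bromine, BrBr
Why: Bromine addition to the C=C bond followed by E1cB loss of HBr from the acidic α-position, the standard bromination–dehydrobromination of an enal.

Step 4
Reactants: 3 (1Z)-2-iodo-4-methylpenta-1,3-dien-1-yl acetate; 6 2-bromoacrolein
Product: 7 (1R,5S)-5-bromo-5-formyl-2-iodo-4,4-dimethylcyclohex-2-en-1-yl acetate
Conditions: (R)-B-o-tolyl diphenylprolinol oxazaborolidine·Tf2NH (20 mol %), CH2Cl2, −78 to −20 °C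
Reagents that add atoms: none
Why: This is a concerted but strongly asynchronous normal-demand [4+2] cycloaddition (catalytic enantioselective Diels–Alder reaction): the boron-bound formyl group makes the CH2 end of 6 electrophilic, it bonds first to the unhindered CH(OAc) terminus of 3, and the developing Me2C/C(I) allyl cation character then closes onto the bromine-bearing carbon. The closest known cases are oxazaborolidine-catalysed additions of 2-bromoacrolein to acyclic dienes and thermal additions of 2-haloacrylonitriles to 1,1-dimethyl-substituted dienes, which also join the halogen-bearing carbon to the CMe2 terminus. The single new ring, the cyclohexene, closes suprafacially on both partners ([π4s+π2s]), forming C1–C6 and C4–C5 and leaving C2=C3. C5 is fixed by the catalyst, which shields one face of the enal, and C1 follows from the 1Z geometry of 3 (OAc outside) together with the Br-endo/CHO-exo orientation typical of 2-haloacroleins and reinforced here by the iodine under the endo region, so that OAc and Br become cis. The step needs regioselectivity, secured because acetoxy is a weaker donor than the two methyl groups plus the C2 substituent, so that both nucleophilicity and accessibility favour the CH(OAc) terminus, while the iodine also twists 3 out of the s-trans form. Any CHO-endo adduct carries the opposite C1 configuration and must be removed by chromatography at this stage.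

Step 5
Reactants: 7 (1R,5S)-5-bromo-5-formyl-2-iodo-4,4-dimethylcyclohex-2-en-1-yl acetate
Product: 8 (1S,5R)-5-acetoxy-1-bromo-4-iodo-2,2-dimethylcyclohex-3-ene-1-carboxylic acid
Conditions: NaClO2, NaH2PO4, 2-methylbut-2-ene, t-BuOH–H2O, 0 °C to rt
Reagents that add atoms: sodium chlorite, [Na+].[O-]Cl=O
Why: Pinnick oxidation, which is selective for the aldehyde, needs no base, changes no stereocentre and should leave the tertiary bromide, the vinyl iodide and the acetate untouched.

Step 6
Reactants: 8 (1S,5R)-5-acetoxy-1-bromo-4-iodo-2,2-dimethylcyclohex-3-ene-1-carboxylic acid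
Product: 11 (1R,5S)-5-bromo-2-iodo-4,4-dimethylcyclohex-2-en-1-yl acetate, via acid chloride 9 (not isolated), via Barton ester 10 (not isolated)
Conditions: (COCl)2, DMF (cat.), CH2Cl2, 0 °C to rt; sodium 2-thioxopyridin-1(2H)-olate, DMAP (cat.), toluene, dark; t-BuSH (excess), hν (W lamp), rt
Reagents that add atoms: none
Why: Barton reductive decarboxylation, in which the α-bromo radical at C5 should take hydrogen from the fast donor t-BuSH axially, on the face away from the pseudoaxial C4 methyl group and syn to H-1, so that bromine becomes equatorial and cis to the acetate.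

Step 7
Reactants: 11 (1R,5S)-5-bromo-2-iodo-4,4-dimethylcyclohex-2-en-1-yl acetate; 12 tributyl(1-ethoxyethenyl)stannane
Product: 13 (1R,5S)-5-bromo-2-(1-ethoxyethenyl)-4,4-dimethylcyclohex-2-en-1-yl acetate
Conditions: Pd2(dba)3 (2.5 mol %), AsPh3 (10 mol %), CuI (10 mol %), NMP, rt to 40 °C; aqueous wash, filtration through Et3N-deactivated silica
Reagents that add atoms: none
Why: Stille coupling, in which the soft ligand AsPh3 and Cu(I) allow oxidative addition into the C(sp2)–I bond near room temperature, where the hindered allylic acetate and the secondary alkyl bromide should not react.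

Step 8
Reactants: 13 (1R,5S)-5-bromo-2-(1-ethoxyethenyl)-4,4-dimethylcyclohex-2-en-1-yl acetate
Product: 14 (1R,5S)-5-bromo-2-(chloroacetyl)-4,4-dimethylcyclohex-2-en-1-yl acetate
Conditions: NCS, THF–H2O, 0 °C
Reagents that add atoms: N-chlorosuccinimide, O=C1CCC(=O)N1Cl; water, O
Why: Electrophilic chlorination of the enol ether, by far the most electron-rich alkene, at its CH2 terminus and hydrolysis of the oxocarbenium ion, the standard way from a 1-ethoxyvinyl group to a halomethyl ketone (iodide is removed in step 7 to avoid halogen scrambling).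

Step 9
Reactants: 14 (1R,5S)-5-bromo-2-(chloroacetyl)-4,4-dimethylcyclohex-2-en-1-yl acetate
Product: 15 (1R,5S)-5-bromo-2-[(1S)-2-chloro-1-hydroxyethyl]-4,4-dimethylcyclohex-2-en-1-yl acetate
Conditions: (S)-Me-CBS (20 mol %), BH3·SMe2, THF, −30 °C; MeOH, aqueous work-up
Reagents that add atoms: none
Why: CBS reduction under reagent control, with the branched cyclohexenyl group as the large and CH2Cl as the small substituent, the same arrangement by which the (S)-catalyst turns phenacyl chloride into the (S)-chlorohydrin, so the carbinol centre should be S.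

Step 10
Reactants: 15 (1R,5S)-5-bromo-2-[(1S)-2-chloro-1-hydroxyethyl]-4,4-dimethylcyclohex-2-en-1-yl acetate
Product: 16 (1R,5S)-5-bromo-2-[(1R)-1-bromo-2-chloroethyl]-4,4-dimethylcyclohex-2-en-1-yl acetate
Conditions: CBr4, PPh3, CH2Cl2, 0 °C
Reagents that add atoms: tetrabromomethane, BrC(Br)(Br)Br
Why: Appel reaction, an SN2 displacement of the oxyphosphonium group by bromide with inversion (S to R), in which the SN2′ path is blocked by the CMe2 group next to C3 and ionisation is disfavoured by the β-chlorine.

Compound list
1 | (E)-4-methylpent-2-enal | CC(C)/C=C/C=O | starting material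
2 | (Z)-2-iodo-4-methylpent-2-enal | CC(C)/C=C(\I)C=O | intermediate
3 | (1Z)-2-iodo-4-methylpenta-1,3-dien-1-yl acetate | CC(=O)O/C=C(\I)C=C(C)C | intermediate
4 | acrolein | C=CC=O | starting material
5 | 2,3-dibromopropanal | BrCC(Br)C=O | intermediate
6 | 2-bromoacrolein | C=C(Br)C=O | intermediate
7 | (1R,5S)-5-bromo-5-formyl-2-iodo-4,4-dimethylcyclohex-2-en-1-yl acetate | CC(=O)O[C@@H]1C[C@](C=O)(Br)C(C)(C)C=C1I | intermediate
8 | (1S,5R)-5-acetoxy-1-bromo-4-iodo-2,2-dimethylcyclohex-3-ene-1-carboxylic acid | CC(=O)O[C@@H]1C[C@](C(=O)O)(Br)C(C)(C)C=C1I | intermediate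
9 | (1S,5R)-5-acetoxy-1-bromo-4-iodo-2,2-dimethylcyclohex-3-ene-1-carbonyl chloride | CC(=O)O[C@@H]1C[C@](C(=O)Cl)(Br)C(C)(C)C=C1I | intermediate
10 | 2-thioxopyridin-1(2H)-yl (1S,5R)-5-acetoxy-1-bromo-4-iodo-2,2-dimethylcyclohex-3-ene-1-carboxylate | CC(=O)O[C@@H]1C[C@](C(=O)ON2C=CC=CC2=S)(Br)C(C)(C)C=C1I | intermediate
11 | (1R,5S)-5-bromo-2-iodo-4,4-dimethylcyclohex-2-en-1-yl acetate | CC(=O)O[C@@H]1C[C@H](Br)C(C)(C)C=C1I | intermediate
12 | tributyl(1-ethoxyethenyl)stannane | CCCC[Sn](CCCC)(CCCC)C(=C)OCC | starting material
13 | (1R,5S)-5-bromo-2-(1-ethoxyethenyl)-4,4-dimethylcyclohex-2-en-1-yl acetate | CC(=O)O[C@@H]1C[C@H](Br)C(C)(C)C=C1C(=C)OCC | intermediate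
14 | (1R,5S)-5-bromo-2-(chloroacetyl)-4,4-dimethylcyclohex-2-en-1-yl acetate | CC(=O)O[C@@H]1C[C@H](Br)C(C)(C)C=C1C(=O)CCl | intermediate
15 | (1R,5S)-5-bromo-2-[(1S)-2-chloro-1-hydroxyethyl]-4,4-dimethylcyclohex-2-en-1-yl acetate | CC(=O)O[C@@H]1C[C@H](Br)C(C)(C)C=C1[C@H](O)CCl | intermediate
16 | (1R,5S)-5-bromo-2-[(1R)-1-bromo-2-chloroethyl]-4,4-dimethylcyclohex-2-en-1-yl acetate | CC(=O)O[C@@H]1C[C@H](Br)C(C)(C)C=C1[C@@H](Br)CCl | target

Total step count: 10. Longest linear sequence: 9 (steps 1, 2 and 4 to 10).

Steps most likely to fail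

**Step 4.** The cycloaddition has to join two fully substituted carbons using a diene of modest nucleophilicity. It may stall while the enal polymerises, divert into a stepwise path, or lose the Br-endo orientation on which the C1 configuration depends. The fallback sets out from 3 and acrolein 4.
- The same catalyst family (enantiomer chosen for 1R) should give, through the usual CHO-endo mode, (1R,5S)-5-formyl-2-iodo-4,4-dimethylcyclohex-2-en-1-yl acetate F1. In F1 the new C4–C5 bond ends at a tertiary carbon only.
- TMSOTf/Et3N turns it into the silyl enol ether (1R)-2-iodo-4,4-dimethyl-5-[(trimethylsilyloxy)methylidene]cyclohex-2-en-1-yl acetate F2.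
- NBS should brominate F2 on the face away from the pseudoaxial methyl group. This gives (1R,5R)-5-bromo-5-formyl-2-iodo-4,4-dimethylcyclohex-2-en-1-yl acetate F3, the C5 epimer of 7.
- Under the conditions of steps 5 and 6, F3 passes through the epimeric carboxylic acid F4, the epimeric acid chloride F5 and the epimeric Barton ester F6.
- Because C5 becomes a radical, the sequence comes back to the route at 11.

**Step 6.** Facial selectivity in the hydrogen-atom transfer may be insufficient, or the homoallylic radical may undergo vinyl migration before it is trapped. The fallback sets C5 by substitution instead and sets out from 10.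
- Photolysis of 10 under O2 with t-BuSH (decarboxylative oxygenation) and a reductive work-up should collapse the α-bromo hydroperoxide to the ketone (1R)-2-iodo-4,4-dimethyl-5-oxocyclohex-2-en-1-yl acetate F7.
- Reagent-controlled, base-free CBS reduction with (S)-Me-CBS (CMe2 side large, CH2 side small) should give the trans alcohol (1R,5R)-5-hydroxy-2-iodo-4,4-dimethylcyclohex-2-en-1-yl acetate F8.
- An Appel reaction with inversion (CBr4, PPh3) comes back to the route at 11. This is the known oxidation-level tactic for bromides next to a gem-dimethyl group in cyclohexanes.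

**Step 7.** Ionisation of the allylic acetate by Pd(0) may compete with oxidative addition into the hindered C–I bond. That would scramble C1 or cause elimination. The fallback is palladium-free and sets out from 11.
- A Nozaki–Hiyama–Kishi reaction (CrCl2, NiCl2 cat., DMF) with freshly prepared anhydrous chloroacetaldehyde should give (1R,5S)-5-bromo-2-(2-chloro-1-hydroxyethyl)-4,4-dimethylcyclohex-2-en-1-yl acetate F9 as a mixture at the carbinol carbon.
- Dess–Martin oxidation comes back to the route at 14.

Further compounds
F1 | step 4 | (1R,5S)-5-formyl-2-iodo-4,4-dimethylcyclohex-2-en-1-yl acetate | CC(=O)O[C@@H]1C[C@H](C=O)C(C)(C)C=C1I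
F2 | step 4 | (1R)-2-iodo-4,4-dimethyl-5-[(trimethylsilyloxy)methylidene]cyclohex-2-en-1-yl acetate | CC(=O)O[C@@H]1CC(=CO[Si](C)(C)C)C(C)(C)C=C1I
F3 | step 4 | (1R,5R)-5-bromo-5-formyl-2-iodo-4,4-dimethylcyclohex-2-en-1-yl acetate | CC(=O)O[C@@H]1C[C@@](C=O)(Br)C(C)(C)C=C1I
F4 | step 4 | (1R,5R)-5-acetoxy-1-bromo-4-iodo-2,2-dimethylcyclohex-3-ene-1-carboxylic acid | CC(=O)O[C@@H]1C[C@@](C(=O)O)(Br)C(C)(C)C=C1I
F5 | step 4 | (1R,5R)-5-acetoxy-1-bromo-4-iodo-2,2-dimethylcyclohex-3-ene-1-carbonyl chloride | CC(=O)O[C@@H]1C[C@@](C(=O)Cl)(Br)C(C)(C)C=C1I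
F6 | step 4 | 2-thioxopyridin-1(2H)-yl (1R,5R)-5-acetoxy-1-bromo-4-iodo-2,2-dimethylcyclohex-3-ene-1-carboxylate | CC(=O)O[C@@H]1C[C@@](C(=O)ON2C=CC=CC2=S)(Br)C(C)(C)C=C1I
F7 | step 6 | (1R)-2-iodo-4,4-dimethyl-5-oxocyclohex-2-en-1-yl acetate | CC(=O)O[C@@H]1CC(=O)C(C)(C)C=C1I
F8 | step 6 | (1R,5R)-5-hydroxy-2-iodo-4,4-dimethylcyclohex-2-en-1-yl acetate | CC(=O)O[C@@H]1C[C@@H](O)C(C)(C)C=C1I
F9 | step 7 | (1R,5S)-5-bromo-2-(2-chloro-1-hydroxyethyl)-4,4-dimethylcyclohex-2-en-1-yl acetate | CC(=O)O[C@@H]1C[C@H](Br)C(C)(C)C=C1C(O)CCl
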